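The rate constants are assumed; no experiment stands behind them.

The constants of this cycle say where the target stops, so I began from them.

    partner + free catalyst ⇌ catalyst intermediate A (K1 = 12 M⁻¹, k1 = 18 M⁻¹ s⁻¹)
    starting material + catalyst intermediate A ⇌ catalyst intermediate B (K2 = 9.7 M⁻¹, k2 = 67 M⁻¹ s⁻¹)
    catalyst intermediate B ⇌ by-product + catalyst intermediate C (K3 = 0.21 M, k3 = 0.022 s⁻¹)
    catalyst intermediate C → free catalyst + target (k4 = 0.073 s⁻¹)
    starting material + target → side product (k5 = 0.0013 M⁻¹ s⁻¹)
    starting material + protic impurity → quenched substrate (k6 = 3.0 × 10⁻⁴ M⁻¹ s⁻¹)

in all of them: protic impurity 33.0 mM; free catalyst 73 µM; time 50 h

|  | starting material | partner | remark |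
|---|---|---|---|
| winter | 33 mM | 36.3 mM (fed, over 30 h) | all else is in the flask from the start; the feed brings no volume worth counting |
| noon | 33 mM | 36.3 mM | everything together at the start |
| midnight | 33 mM (fed, over 30 h) | 36.3 mM | all else is in the flask from the start; the feed brings no volume worth counting |

- percent here means starting material units held: one side product counts as two
- run time (winter): 50 h

- the flask that comes out highest in amount of side product, in percent of the starting material charged; "all alike" if 1.5 percentage points covers them all (winter / noon / midnight / all alike)
- amount of side product at the end, in percent of the starting material charged, winter
- amount of side product at the end, in percent of the starting material charged, noon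
- amount of side product at the end, in percent of the starting material charged, midnight

I took the by-product step as the rate-limiting step. Catalyst intermediate B falls back faster than it goes forward, and the constant of the last step, 0.073 s⁻¹, is larger than the 0.022 s⁻¹ of the by-product step. I expected turnovers to use a quarter of the starting material charge in partner, which leaves about 28.0 mM. Late in a run I counted the catalyst as free catalyst plus intermediate A, which puts 18.4 µM in intermediate A. Leaving out intermediates B and C was an approximation, and it is a poor one at the start of noon, where the equilibrium constant of the second step times starting material is 0.32.

turnover constant = rate constant of the by-product step × equilibrium constant of the second step × intermediate A = 3.92 × 10⁻⁶ s⁻¹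

Target forms at this constant times starting material, and it is lost at 0.0013 M⁻¹ s⁻¹ times starting material times target. Starting material stands in both rates and cancels. This gives the target ceiling, the turnover constant over the side-product constant.

target ceiling = 3.02 mM, or 9.14 % of the charge

At the target ceiling each turnover costs two units of starting material. My first way to noon's side product held starting material at its charge for the whole run and gave 123 %, more than was charged. My second way was the balance of starting material, the limiting reagent. With mean impurity at 24.8 mM, the quench constant is 7.43 × 10⁻⁶ s⁻¹.

loss constant = twice the turnover constant + quench constant = 1.53 × 10⁻⁵ s⁻¹

turnover share = 51.4 %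

side product = share × (charge used + ceiling) − twice the ceiling

The half-life of starting material is 12.6 h, shorter than the run, so the first way cheats. The balance gives noon 34.5 %.

For midnight I let each fed portion decay for its own time, which gives 29.4 %. For winter I took partner at 14.0 mM during the feed, so the turnover constant there is 2.24 × 10⁻⁶ s⁻¹, and this gives 23.1 %. My highest flask is noon.

The forecast also named noon, with winter 15 %, noon 34 % and midnight 25 %, holding that “feeding partner starves target formation while the impurity eats the starting material”. Its winter and midnight figures differ from mine.

The simulation gave noon as highest, with winter 23.0 %, noon 35.1 % and midnight 29.8 %. The winter flask ended with 7.77 % target and the noon flask with 8.59 %, both read at 50.0 h, against my ceiling of 9.14 %.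

For the neighbour of noon charged with 9.1 mM of partner, I spent partner in the same proportion, leaving 7.03 mM. The ceiling there is 2.83 % of the charge. That neighbour ended with 2.46 % target and 16.2 % side product.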